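## Retrosynthetic overview
1. Sarothralin ⇒ (loss of 2 MeOH, two C-acylations in one pot) an acyclic bis-polyketide strung on a glutarate. Glutarate C3 is the CH2 bridge, C2/C4 are the two ring carbons it joins, and C1/C5 are one C–OH carbon of each ring.
2. Aromatic half ⇒ glutarate α-carbanion + 4-prenyloxy-6-phenyl-2-pyrone (attack at C2, ring opening). O1–C6(Ph) of the pyrone becomes the benzoyl group, so the prenyl ether sits ortho to it and no phenol has to be differentiated.
3. Filicinic half ⇒ the other glutarate α-carbanion + 6-isopropyl-3,3-dimethylpyran-2,4-dione, a vinylogous anhydride that carries CMe2 and the masked isobutyryl group.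
4. Both lactones ⇒ formal [3+3] of a malonyl dichloride with a methyl ketone (enol) partner; the prenyl group comes from prenol by Mitsunobu reaction.
5. Ring order: the two sacrificial O-heterocycles are made first, in separate branches. In the last operation the pyrone is opened and both carbocycles close, aromatic ring first and filicinic ring second. The phenyl ring is bought.

Assumption: the target SMILES has no stereocentre and no stereogenic C=C (sarothralin is achiral, and the drawn dienol is one tautomer of the β-triketone). There is therefore no enantiomer to select and no step has to set configuration.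

## Route

Step 1
Reactants: 1 1-phenyl-1-(trimethylsilyloxy)ethene; 2 malonyl dichloride
Product: 3 4-hydroxy-6-phenyl-2H-pyran-2-one
Conditions: Et2O, −78 °C → rt; filter the precipitated product
Reagents that add atoms: none
Why: Uncatalysed C-acylation of the silyl enol ether by the bis-acid chloride, then O-acylation of the resulting β-diketone enol (Effenberger-type pyrone synthesis, formal [3+3]), gives the pyrone in which the only free OH is the oxygen that will carry the prenyl group.

Step 2
Reactants: 3 4-hydroxy-6-phenyl-2H-pyran-2-one; 4 3-methylbut-2-en-1-ol (prenol)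
Product: 5 4-[(3-methylbut-2-en-1-yl)oxy]-6-phenyl-2H-pyran-2-one
Conditions: PPh3, DIAD, THF, 0 °C → rt
Reagents that add atoms: none
Why: In this Mitsunobu etherification the acidic pyrone 4-OH (pKa about 5) is alkylated at O-4 by SN2 on the primary oxyphosphonium salt, which avoids the C-3 alkylation seen with prenyl halides, and the neutral room-temperature conditions prevent Claisen rearrangement of the allyl vinyl ether.

Step 3
Reactants: 6 3-methylbutan-2-one; 7 2,2-dimethylmalonyl dichloride
Product: 8 3,3-dimethyl-6-(propan-2-yl)-2H-pyran-2,4(3H)-dione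
Conditions: MgBr2·OEt2 (2.5 equiv), i-Pr2NEt (3 equiv), CH2Cl2, 0 °C → rt, 6 added slowly to 7 (1.1 equiv)
Reagents that add atoms: none
Why: Soft-enolisation crossed Claisen acylation puts the first acyl chloride on the less hindered CH3 carbon, and the magnesium β-diketonate then O-acylates the second, ketene-incapable acid chloride in a six-membered lactonisation favoured by the gem-dimethyl effect (formal [3+3]).

Step 4
Reactants: 9 dimethyl glutarate; 8 3,3-dimethyl-6-(propan-2-yl)-2H-pyran-2,4(3H)-dione
Product: 10 dimethyl 2-(2,2,6-trimethyl-3,5-dioxoheptanoyl)pentanedioate (racemic)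
Conditions: 9 (2.2 equiv), LDA (2.2 equiv, commercial solution), THF, −78 °C, 45 min; 8 (1.0 equiv), −78 → −40 °C, 2 h; AcOH, −78 °C; excess 9 removed by distillation
Reagents that add atoms: none
Why: This is a crossed Claisen acylation with ring opening (Fujimoto–Belleau-type attack of a carbanion on an enol lactone) in which C2 of vinylogous anhydride 8 is the activated carbonyl and expels a β-diketonate; the second enolate equivalent deprotonates the new β-keto ester, so the dianion has every nearby carbonyl enolised and neither reacts twice nor cyclises before the cold quench, and the new stereocentre is racemic, labile and erased in Step 5.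

Step 5
Reactants: 10 dimethyl 2-(2,2,6-trimethyl-3,5-dioxoheptanoyl)pentanedioate; 5 4-[(3-methylbut-2-en-1-yl)oxy]-6-phenyl-2H-pyran-2-one
Product: 13 sarothralin, via acyclic bis-adduct 11 (not isolated), via ring-A-closed keto ester 12 (not isolated)
Conditions: LDA (3.1 equiv), THF, −78 °C, 1 h; 5 (1.0 equiv), −78 °C, 1 h; LDA (1.1 equiv), −78 °C → rt, 3 h; MeOH (5 equiv), rt, 2 h; cold 1 M HCl
Reagents that add atoms: none
Why: Proposed new method: of the three anionic sites in the trianion of 10 only the last-formed ester enolate is reactive (Hauser polyanion rule), and it attacks the unhindered lactone C=O of 5 as ester-bearing carbanions do with 4-alkoxy-2-pyrones (Staunton-type pyrone condensation), opening the ring to 11, whose former ring double bond holds old pyrone C5 next to the glutarate ester; C-acylation there (biomimetic Claisen cyclisation of a 3,5,7-triketo ester to an acylphloroglucinol, with the competing aldol mode blocked because its nucleophilic carbon is fully substituted and cannot aromatise) gives aromatic 12, the methoxide/methanol set free re-protonates the β-keto ester enolate so that the β-diketonate carbon closes onto the second ester (Lacey–Dieckmann-type closure to a cyclic β-triketone), both closures are pulled by formation of the stable tetra-anion of 13, all other ring sizes available are 4 or 8, and the labile stereocentres of 11 and 12 vanish so the product is achiral.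

## Compound list
1 | 1-phenyl-1-(trimethylsilyloxy)ethene | C=C(O[Si](C)(C)C)c1ccccc1 | starting material
2 | malonyl dichloride | O=C(Cl)CC(=O)Cl | starting material
3 | 4-hydroxy-6-phenyl-2H-pyran-2-one | OC1=CC(=O)OC(=C1)c1ccccc1 | intermediate
4 | 3-methylbut-2-en-1-ol (prenol) | CC(C)=CCO | starting material
5 | 4-[(3-methylbut-2-en-1-yl)oxy]-6-phenyl-2H-pyran-2-one | CC(C)=CCOC1=CC(=O)OC(=C1)c1ccccc1 | intermediate
6 | 3-methylbutan-2-one | CC(=O)C(C)C | starting material
7 | 2,2-dimethylmalonyl dichloride | CC(C)(C(=O)Cl)C(=O)Cl | starting material
8 | 3,3-dimethyl-6-(propan-2-yl)-2H-pyran-2,4(3H)-dione | CC(C)C1=CC(=O)C(C)(C)C(=O)O1 | intermediate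
9 | dimethyl glutarate (dimethyl pentanedioate) | COC(=O)CCCC(=O)OC | starting material
10 | dimethyl 2-(2,2,6-trimethyl-3,5-dioxoheptanoyl)pentanedioate (racemic, labile centre) | COC(=O)CCC(C(=O)OC)C(=O)C(C)(C)C(=O)CC(=O)C(C)C | intermediate
11 | dimethyl 2-{(2E)-3-[(3-methylbut-2-en-1-yl)oxy]-5-oxo-5-phenylpent-2-enoyl}-4-(2,2,6-trimethyl-3,5-dioxoheptanoyl)pentanedioate (present as its tetra-anion, labile centres unassigned) | COC(=O)C(CC(C(=O)OC)C(=O)C(C)(C)C(=O)CC(=O)C(C)C)C(=O)/C=C(\CC(=O)c1ccccc1)OCC=C(C)C | intermediate
12 | methyl 2-{[3-benzoyl-2,6-dihydroxy-4-(3-methylbut-2-enyloxy)phenyl]methyl}-4,4,8-trimethyl-3,5,7-trioxononanoate (labile centre unassigned) | CC(C)=CCOc1cc(O)c(CC(C(=O)OC)C(=O)C(C)(C)C(=O)CC(=O)C(C)C)c(O)c1C(=O)c1ccccc1 | intermediate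
13 | sarothralin, 4-{[3-benzoyl-2,6-dihydroxy-4-(3-methylbut-2-enyloxy)phenyl]methyl}-3,5-dihydroxy-6,6-dimethyl-2-(2-methylpropanoyl)cyclohexa-2,4-dien-1-one (achiral) | CC(C)=CCOc1cc(O)c(CC2=C(O)C(C)(C)C(=O)C(C(=O)C(C)C)=C2O)c(O)c1C(=O)c1ccccc1 | target

Total step count: 5. Longest linear sequence: 3 (6/7 → 8 → 10 → 13, or equally 1/2 → 3 → 5 → 13).

## Steps most likely to fail

**Step 5.**
- The risks are the solubility and reactivity of the three- to four-fold anion, attack on 5 at C6 instead of C2, carbanion-accelerated Claisen shift of the prenyl group in 11, slow closure of the filicinic ring, and base-induced scrambling of the methylene bridge.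
- The fallback sets out from 5 and 8 and comes back at 13. It gives up the glutarate linchpin for a Mannich/methylene-trione union.
- Excess lithium enolate of methyl acetate (THF, −78 °C → rt) converts 5 into [4,6-dihydroxy-2-(3-methylbut-2-enyloxy)phenyl](phenyl)methanone F1.
- In a separate flask the same enolate converts 8 into 3,5-dihydroxy-6,6-dimethyl-2-(2-methylpropanoyl)cyclohexa-2,4-dien-1-one (isobutyrylfilicinic acid) F2.
- F2 with aqueous formaldehyde and dimethylamine gives 4-[(dimethylamino)methyl]-3,5-dihydroxy-6,6-dimethyl-2-(2-methylpropanoyl)cyclohexa-2,4-dien-1-one F3.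
- Warming F3 with F1 in dioxane expels the amine. The transient methylene-trione is trapped by the carbon of F1 that lies between the two hydroxyls, which gives 13.

**Step 4.**
- The risks are that the hindered C2 of 8 reacts slowly, that conjugate attack occurs at C6, or that the strongly basic ester enolate deprotonates the isopropyl γ-position.
- The fallback sets out from 8 and comes back at 10. It replaces the lithium enolate by a decarboxylative magnesium-enolate acylation (Masamune–Brooks type).
- Dimethyl malonate is added to methyl acrylate (cat. NaOMe) to give trimethyl propane-1,1,3-tricarboxylate F4.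
- One malonate ester of F4 is saponified (KOH, 1 equiv, MeOH) to 5-methoxy-2-(methoxycarbonyl)-5-oxopentanoic acid F5.
- The magnesium enolate of F5 (i-PrMgCl, 2 equiv, THF, rt → 40 °C) is acylated by 8 and loses CO2 on work-up to give 10.

**Step 3.**
- The risks are over-acylation of 8 by more magnesium enolate, intermolecular bis-acylation of 7, or enolisation on the methine side.
- The fallback sets out from 6 and comes back at 8. It abandons base-mediated enolisation in the presence of the acid chloride.
- The kinetic enolate of 6 (LDA, −78 °C) is trapped with TMSCl, and 3-methyl-2-(trimethylsilyloxy)but-1-ene F6 is isolated by distillation.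
- F6 is then combined with 7 in Et2O (−78 °C → rt) under the base-free, Lewis-acid-free acylation–lactonisation used in Step 1.

## Further compounds
F1 | step 5 | [4,6-dihydroxy-2-(3-methylbut-2-enyloxy)phenyl](phenyl)methanone | CC(C)=CCOc1cc(O)cc(O)c1C(=O)c1ccccc1
F2 | step 5 | 3,5-dihydroxy-6,6-dimethyl-2-(2-methylpropanoyl)cyclohexa-2,4-dien-1-one (isobutyrylfilicinic acid) | CC(C)C(=O)C1=C(O)C=C(O)C(C)(C)C1=O
F3 | step 5 | 4-[(dimethylamino)methyl]-3,5-dihydroxy-6,6-dimethyl-2-(2-methylpropanoyl)cyclohexa-2,4-dien-1-one | CN(C)CC1=C(O)C(C)(C)C(=O)C(C(=O)C(C)C)=C1O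
F4 | step 4 | trimethyl propane-1,1,3-tricarboxylate | COC(=O)CCC(C(=O)OC)C(=O)OC
F5 | step 4 | 5-methoxy-2-(methoxycarbonyl)-5-oxopentanoic acid (racemic) | COC(=O)CCC(C(=O)O)C(=O)OC
F6 | step 3 | 3-methyl-2-(trimethylsilyloxy)but-1-ene | C=C(O[Si](C)(C)C)C(C)C
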